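Ring B (C3a–C4–C5–C6–C7–C7a, octahydroindene numbering) is traced back to the cyclopentane of the D-ribose-derived enone 1. This enone brings the cis C5/C6 oxygens and steers C7, C7a and C4. The route rests on disconnecting C2–C3 and returning C7a from C3a to C4. Forward, one Prins–pinacol step lets the vinyl group on C4 attack an oxocarbenium ion at C2, after which C7a shifts from C4 to C3a. Ring A closes, the five-membered carbocycle becomes six-membered ring B, and a C4 ketone (the later exocyclic methylene) appears. The step exploits the 1,4-relation C2(O)–C3–C3a–C4 and the fusion bond C3a–C7a. The precursor is a tricyclic vinyl lactol benzyl ether.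

Key step: step 7

Remark on numbering, with one assumption:
- The locants C1–C7a of the target core are used for every intermediate, and C1′ is the carbinol carbon of the side chain.
- β is the face of the C5/C6 oxygens and α is the opposite face. Ring A is the cyclopentanone and ring B the cyclohexane.
- C2 of 18 and 19 is an anomeric mixture. C2 of 20–24 is drawn as the expected β-epimer, and both epimers converge in step 10.
- Assumption: 1, 27 and 30 are bought as single stereoisomers.

Step 1
Reactants: 1 (3aR,6aR)-2,2-dimethyl-3a,6a-dihydro-4H-cyclopenta[d][1,3]dioxol-4-one; 2 isopropylmagnesium chloride; 3 chlorotrimethylsilane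
Product: 4 silyl enol ether (C4–OSiMe3, C4=C7a, 7α-isopropyl, 5β,6β-O-isopropylidene)
Conditions: 2, CuBr·SMe2 (10 mol %), 3, THF, −78 °C
Reagents that add atoms: isopropylmagnesium chloride CC(C)[Mg]Cl; chlorotrimethylsilane C[Si](C)(C)Cl
Why: Copper-catalysed conjugate addition of the Grignard reagent, accelerated and trapped by Me3SiCl, takes place on the convex face anti to the acetonide and so sets C7 (isopropyl α).

Step 2
Reactants: 4 silyl enol ether; 5 methyl iodoacetate
Product: 7 keto ester (C4 ketone, 7aβ-CH2CO2Me, 7a-H α, 7α-isopropyl, 5β,6β-acetonide), via lithium ketone enolate 6 (not isolated)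
Conditions: MeLi, THF, 0 °C; then 5, DMPU, −78 → −30 °C
Reagents that add atoms: methyl iodoacetate COC(=O)CI
Why: Cleavage of the silyl enol ether gives the regiodefined enolate, whose SN2 alkylation occurs anti to the neighbouring isopropyl group and sets C7a in the trans arrangement that is also the equilibrium one.

Step 3
Reactants: 7 keto ester; 8 vinylmagnesium bromide
Product: 10 tricyclic γ-lactone (4α-vinyl, C4–Oβ–C2(=O)–C1H2–C7a, cis-fused), via bromomagnesium alkoxide 9 (not isolated)
Conditions: 8, LaCl3·2LiCl, THF, −78 °C → rt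
Reagents that add atoms: vinylmagnesium bromide C=C[Mg]Br
Why: Lanthanum-assisted Grignard 1,2-addition from the convex α face (opposite to the acetonide and the C7a arm) sets C4, and the β-alkoxide, cis to the ester arm, lactonises on warming.

Step 4
Reactants: 10 tricyclic γ-lactone; 11 acetaldehyde
Product: 14 syn-aldol lactone (1S,1′R; 1-[(R)-1-hydroxyethyl], side chain cis to 7a-H), via lithium lactone enolate 12 (not isolated), via zirconium lactone enolate 13 (not isolated)
Conditions: LiN(i-Pr)2, THF, −78 °C; Cp2ZrCl2, −78 °C; then 11, −78 °C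
Reagents that add atoms: acetaldehyde CC=O
Why: In this aldol addition the aldehyde meets the convex face of the cis-fused lactone (sets C1), and zirconium enolates give the syn (erythro) aldol whatever the enolate geometry (sets C1′ as R).

Step 5
Reactants: 14 syn-aldol lactone; 15 tert-butylchlorodiphenylsilane
Product: 16 TBDPS ether of 14
Conditions: 15, imidazole, DMAP (cat.), DMF, 40 °C
Reagents that add atoms: tert-butylchlorodiphenylsilane CC(C)(C)[Si](Cl)(c1ccccc1)c1ccccc1
Why: Standard silylation touches no stereocentre, and the acid-stable TBDPS group is chosen because it must outlast SnCl4 and the later ketal hydrolysis.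

Step 6
Reactants: 16 TBDPS ether lactone; 17 benzyl alcohol
Product: 19 lactol benzyl ether (mixed acetal at C2, anomeric mixture), via lactol 18 (not isolated)
Conditions: i-Bu2AlH, CH2Cl2, −78 °C; work-up; crude, 17, PPTS (cat.), 4 Å MS, CH2Cl2, rt
Reagents that add atoms: benzyl alcohol OCc1ccccc1
Why: Partial lactone reduction stops at the aluminium hemiacetal at low temperature, and acid-catalysed acetalisation fixes the lactol as its benzyl ether, whose anomeric centre is inconsequential because it is ionised in step 7.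

Step 7
Reactants: 19 lactol benzyl ether
Product: 21 trans-fused hydrindan-4-one (2β-benzyloxy, 1α-[(R)-1-(TBDPS-oxy)ethyl], 3a-H β, 7a-H α, 7α-isopropyl, 5β,6β-acetonide), via cis-fused ketone 20 (not isolated)
Conditions: SnCl4 (1.2 equiv), CH2Cl2, −78 → −20 °C; aq NaHCO3; crude, DBU (cat.), toluene, 40 °C
Reagents that add atoms: none
Why: SnCl4, held by the cis C4 and C5 oxygens, cleaves the ring C2–O bond of the acetal (chelation-induced endocyclic cleavage, as in Lewis acid glycoside anomerisation) to give an open-chain O-benzyl oxocarbenium ion at C2 and a tin alkoxide at C4, whereas loss of the benzyloxy group is reversible and unproductive. The terminal vinyl carbon C3 attacks C2 through a chair (6-endo-trig at the alkene, side chain and OBn equatorial), which closes the carbocycle C2–C1–C7a–C4–C3a–C3 and places the charge on C3a next to the alkoxide. The pinacol shift of C7a from C4 to C3a contracts this ring to ring A and widens the cyclopentane C4–C5–C6–C7–C7a to ring B by insertion of C3a, with the C4 ketone as sink; this is the Prins–pinacol ring-enlarging cyclopentane annulation known for 1-alkenyl-2-(2,2-dialkoxyethyl)cycloalkanol derivatives and for cyclic acetals of allylic diols. C7a migrates suprafacially with retention, so C3a first forms cis (20), C2 follows from the equatorial OBn and is erased in step 10, and both anomers of 19 converge on one cation. DBU then equilibrates C3a through the C4 enolate to trans-fused 21, which is favoured because in 20 C3 stands syn-axial to the axial C5 oxygen, while the equatorial C5–H and C6–O bonds are poorly aligned for epimerisation or β-elimination. The step needs C7a rather than C5 to migrate, which is secured by the electron-withdrawing oxygen on C5 and by the strain of the bridged alternative.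

Step 8
Reactants: 21 trans-fused hydrindan-4-one
Product: 22 2β-hydroxy hydrindan-4-one
Conditions: H2 (1 atm), Pd/C, EtOAc, rt
Reagents that add atoms: none
Why: Catalytic hydrogenolysis of the benzyl ether is clean here because no C=C bond is present at this stage and silyl ether, ketal and ketone are inert to H2 over Pd/C.

Step 9
Reactants: 22 2β-hydroxy hydrindan-4-one; 23 methyltriphenylphosphonium bromide
Product: 24 4-methylene-2β-ol
Conditions: 23, KOt-Bu (excess), THF, 0 → 50 °C
Reagents that add atoms: methyltriphenylphosphonium bromide C[P+](c1ccccc1)(c1ccccc1)c1ccccc1.[Br-]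
Why: Wittig methylenation, well established for α-alkoxy ketones flanked by ketals, converts C4=O into the exocyclic methylene; excess ylide only deprotonates the C2 alcohol, and C3a is already at its equilibrium configuration.

Step 10
Reactants: 24 4-methylene-2β-ol
Product: 25 4-methylene-2-ketone (C1′–OTBDPS, 5β,6β-acetonide)
Conditions: Dess–Martin periodinane, CH2Cl2, 0 °C → rt
Reagents that add atoms: none
Why: Dess–Martin oxidation under non-basic conditions gives the C2 ketone without β-elimination of the silyloxy group, removes the C2 stereocentre and leaves C1 in the configuration (side chain cis to 7a-H) that is expected to be the equilibrium one as well.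

Step 11
Reactants: 25 4-methylene-2-ketone
Product: 26 5β,6β-diol
Conditions: AcOH/H2O (4:1), 50 °C
Reagents that add atoms: none
Why: Acid-catalysed ketal hydrolysis releases the cis-diol, while the TBDPS ether and the β-silyloxy ketone tolerate weak aqueous acid.

Step 12
Reactants: 26 5β,6β-diol; 27 (S)-2-methylbutanoic anhydride
Product: 29 6-O-[(S)-2-methylbutanoyl] 5β-ol, via stannylene acetal 28 (not isolated)
Conditions: Bu2SnO, MeOH, reflux; evaporate; 27, toluene, 0 °C → rt
Reagents that add atoms: (S)-2-methylbutanoic anhydride CC[C@H](C)C(=O)OC(=O)[C@@H](C)CC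
Why: In stannylene-acetal-mediated monoacylation of a cis axial/equatorial diol the equatorial oxygen (C6–O, kept dicoordinate by the neighbouring isopropyl group) is the nucleophilic one, and the absence of amine base protects the α-stereocentre brought in by 27.

Step 13
Reactants: 29 6-O-acyl 5β-ol; 30 (E)-3-methylpent-2-enoic acid
Product: 31 5,6-diester silyl ether
Conditions: 30, DCC, DMAP, CH2Cl2, 0 °C → rt
Reagents that add atoms: (E)-3-methylpent-2-enoic acid OC(=O)/C=C(\C)CC
Why: Steglich esterification acylates the remaining axial allylic C5 hydroxyl with retention at C5, and carbodiimide activation avoids the ketene pathway that would deconjugate or isomerise the E-enoate.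

Step 14
Reactants: 31 5,6-diester silyl ether; 32 acetic anhydride
Product: 34 target CNP0124625.1, via secondary alcohol 33 (not isolated)
Conditions: HF·pyridine, THF, 0 °C → rt; work-up; crude, 32, pyridine, 0 °C → rt
Reagents that add atoms: acetic anhydride CC(=O)OC(C)=O
Why: Acidic fluoride cleaves the Si–O bond without base-induced retro-aldol reaction or elimination, and acetylation in pyridine alone gives the β-acetoxy ketone with C1′ (R) unchanged.

Compound list
1 | (3aR,6aR)-2,2-dimethyl-3a,6a-dihydro-4H-cyclopenta[d][1,3]dioxol-4-one | O=C1C=C[C@H]2OC(C)(C)O[C@@H]12 | starting material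
2 | isopropylmagnesium chloride | CC(C)[Mg]Cl | starting material
3 | chlorotrimethylsilane | C[Si](C)(C)Cl | starting material
4 | silyl enol ether (7α-isopropyl, 5β,6β-acetonide) | C[Si](C)(C)OC1=C[C@H](C(C)C)[C@H]2OC(C)(C)O[C@@H]12 | intermediate
5 | methyl iodoacetate | COC(=O)CI | starting material
6 | lithium ketone enolate | [Li]OC1=C[C@H](C(C)C)[C@H]2OC(C)(C)O[C@@H]12 | intermediate
7 | keto ester (7aβ-CH2CO2Me, 7α-isopropyl) | O=C1[C@@H](CC(=O)OC)[C@H](C(C)C)[C@H]2OC(C)(C)O[C@@H]12 | intermediate
8 | vinylmagnesium bromide | C=C[Mg]Br | starting material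
9 | bromomagnesium alkoxide (4α-vinyl, 4β-O) | C=C[C@]1(O[Mg]Br)[C@@H](CC(=O)OC)[C@H](C(C)C)[C@H]2OC(C)(C)O[C@@H]12 | intermediate
10 | tricyclic γ-lactone | C=C[C@]12OC(=O)C[C@H]1[C@H](C(C)C)[C@H]3OC(C)(C)O[C@@H]23 | intermediate
11 | acetaldehyde | CC=O | starting material
12 | lithium lactone enolate | C=C[C@]12OC(O[Li])=C[C@H]1[C@H](C(C)C)[C@H]3OC(C)(C)O[C@@H]23 | intermediate
13 | zirconium lactone enolate | C=C[C@]12OC(O[Zr](Cl)(C4C=CC=C4)C4C=CC=C4)=C[C@H]1[C@H](C(C)C)[C@H]3OC(C)(C)O[C@@H]23 | intermediate
14 | syn-aldol lactone (1S,1′R) | C=C[C@]12OC(=O)[C@H]([C@@H](C)O)[C@H]1[C@H](C(C)C)[C@H]3OC(C)(C)O[C@@H]23 | intermediate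
15 | tert-butylchlorodiphenylsilane | CC(C)(C)[Si](Cl)(c1ccccc1)c1ccccc1 | starting material
16 | TBDPS ether lactone | C=C[C@]12OC(=O)[C@H]([C@@H](C)O[Si](c4ccccc4)(c4ccccc4)C(C)(C)C)[C@H]1[C@H](C(C)C)[C@H]3OC(C)(C)O[C@@H]23 | intermediate
17 | benzyl alcohol | OCc1ccccc1 | starting material
18 | lactol (anomeric mixture) | C=C[C@]12OC(O)[C@H]([C@@H](C)O[Si](c4ccccc4)(c4ccccc4)C(C)(C)C)[C@H]1[C@H](C(C)C)[C@H]3OC(C)(C)O[C@@H]23 | intermediate
19 | lactol benzyl ether (anomeric mixture) | C=C[C@]12OC(OCc4ccccc4)[C@H]([C@@H](C)O[Si](c4ccccc4)(c4ccccc4)C(C)(C)C)[C@H]1[C@H](C(C)C)[C@H]3OC(C)(C)O[C@@H]23 | intermediate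
20 | cis-fused hydrindan-4-one (3a-H α) | O=C1[C@H]2C[C@@H](OCc3ccccc3)[C@H]([C@@H](C)O[Si](c3ccccc3)(c3ccccc3)C(C)(C)C)[C@H]2[C@H](C(C)C)[C@@H](OC3(C)C)[C@H]1O3 | intermediate
21 | trans-fused hydrindan-4-one (3a-H β) | O=C1[C@@H]2C[C@@H](OCc3ccccc3)[C@H]([C@@H](C)O[Si](c3ccccc3)(c3ccccc3)C(C)(C)C)[C@H]2[C@H](C(C)C)[C@@H](OC3(C)C)[C@H]1O3 | intermediate
22 | 2β-hydroxy hydrindan-4-one | O=C1[C@@H]2C[C@@H](O)[C@H]([C@@H](C)O[Si](c3ccccc3)(c3ccccc3)C(C)(C)C)[C@H]2[C@H](C(C)C)[C@@H](OC3(C)C)[C@H]1O3 | intermediate
23 | methyltriphenylphosphonium bromide | C[P+](c1ccccc1)(c1ccccc1)c1ccccc1.[Br-] | starting material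
24 | 4-methylene-2β-ol | C=C1[C@@H]2C[C@@H](O)[C@H]([C@@H](C)O[Si](c3ccccc3)(c3ccccc3)C(C)(C)C)[C@H]2[C@H](C(C)C)[C@@H](OC3(C)C)[C@H]1O3 | intermediate
25 | 4-methylene-2-ketone | C=C1[C@@H]2CC(=O)[C@H]([C@@H](C)O[Si](c3ccccc3)(c3ccccc3)C(C)(C)C)[C@H]2[C@H](C(C)C)[C@@H](OC3(C)C)[C@H]1O3 | intermediate
26 | 5β,6β-diol | C=C1[C@@H]2CC(=O)[C@H]([C@@H](C)O[Si](c3ccccc3)(c3ccccc3)C(C)(C)C)[C@H]2[C@H](C(C)C)[C@@H](O)[C@H]1O | intermediate
27 | (S)-2-methylbutanoic anhydride | CC[C@H](C)C(=O)OC(=O)[C@@H](C)CC | starting material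
28 | dibutylstannylene acetal of 26 | C=C1[C@@H]2CC(=O)[C@H]([C@@H](C)O[Si](c3ccccc3)(c3ccccc3)C(C)(C)C)[C@H]2[C@H](C(C)C)[C@@H](O[Sn]3(CCCC)CCCC)[C@H]1O3 | intermediate
29 | 6-O-[(S)-2-methylbutanoyl] 5β-ol | C=C1[C@@H]2CC(=O)[C@H]([C@@H](C)O[Si](c3ccccc3)(c3ccccc3)C(C)(C)C)[C@H]2[C@H](C(C)C)[C@@H](OC(=O)[C@@H](C)CC)[C@H]1O | intermediate
30 | (E)-3-methylpent-2-enoic acid | OC(=O)/C=C(\C)CC | starting material
31 | 5,6-diester silyl ether | C=C1[C@@H]2CC(=O)[C@H]([C@@H](C)O[Si](c3ccccc3)(c3ccccc3)C(C)(C)C)[C@H]2[C@H](C(C)C)[C@@H](OC(=O)[C@@H](C)CC)[C@H]1OC(=O)/C=C(\C)CC | intermediate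
32 | acetic anhydride | CC(=O)OC(C)=O | starting material
33 | secondary alcohol (C1′–OH) | C=C1[C@@H]2CC(=O)[C@H]([C@@H](C)O)[C@H]2[C@H](C(C)C)[C@@H](OC(=O)[C@@H](C)CC)[C@H]1OC(=O)/C=C(\C)CC | intermediate
34 | CNP0124625.1 (1S,1′R,3aR,5S,6R,7S,7aR; S in the 2-methylbutanoate, E in the enoate) | C=C1[C@@H]2CC(=O)[C@H]([C@@H](C)OC(C)=O)[C@H]2[C@H](C(C)C)[C@@H](OC(=O)[C@@H](C)CC)[C@H]1OC(=O)/C=C(\C)CC | target

Total step count: 14. Longest linear sequence: 14 steps (from 1).

Steps most likely to fail

Step 7.
- Risk: Loss of the benzyloxy group, or opening of the acetonide, may outrun the endocyclic cleavage. The cyclic oxocarbenium ion would then decay by proton loss before the deactivated vinyl group engages.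
- Fallback: This uses a sulfur-stabilised cation on an open-chain substrate whose carbinol oxygen no longer belongs to the acetal. It sets out from lactol 18. PhSH and BF3·OEt2 (CH2Cl2, −40 °C) open it to the bis(phenylthio)acetal carbinol F1. Et3SiOTf and 2,6-lutidine give the triethylsilyl ether F2. Me2S(SMe)BF4 in CH2Cl2 (−45 → 0 °C) then generates the thionium ion for the same Prins–pinacol sequence and gives the cis-fused 2-phenylthio ketone F3, which DBU equilibrates to the trans-fused 2-phenylthio ketone F4. Wittig methylenation gives the methylene sulfide F5, and N-chlorosuccinimide gives the α-chloro sulfide F6. CuCl2 and CuO in aqueous acetone hydrolyse F6 to 25, where the route is rejoined.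

Step 4.
- Risk: Poor syn/anti discrimination at C1′, or retro-aldol equilibration of the metal aldolate, may erode the configuration of the carbinol centre.
- Fallback: C1′ is made by reduction instead of by C–C bond formation. It sets out from 10. LiN(SiMe3)2 (2 equiv) and 1-acetylimidazole (THF, −78 °C) give the α-acetyl lactone F7, whose C1 substituent settles on the convex face. Zn(BH4)2 (Et2O, −20 °C) then reduces the chelated β-keto lactone from the side of the C1 hydrogen. This gives the syn alcohol 14, where the route is rejoined.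

Step 12.
- Risk: Steric shielding of the C6 oxygen by the isopropyl group may divert acylation to the C5 oxygen or cause double acylation.
- Fallback: Kinetic regioselection is replaced by thermodynamic funnelling. It sets out from 26. Monoacylation without regiocontrol ((S)-2-methylbutanoic acid, 1 equiv, DCC, DMAP cat., CH2Cl2) gives 29 together with the C5 monoester F8. Treating the mixture with DABCO (cat.) in toluene at 60 °C lets the acyl group migrate across the cis-diol to the equatorial C6 oxygen. The material converges on 29, where the route is rejoined.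

Further compounds
F1 | step 7 | bis(phenylthio)acetal carbinol | C=C[C@]1(O)[C@@H]([C@H](C(Sc2ccccc2)Sc2ccccc2)[C@@H](C)O[Si](c2ccccc2)(c2ccccc2)C(C)(C)C)[C@H](C(C)C)[C@H]2OC(C)(C)O[C@@H]12
F2 | step 7 | triethylsilyl ether of F1 | C=C[C@]1(O[Si](CC)(CC)CC)[C@@H]([C@H](C(Sc2ccccc2)Sc2ccccc2)[C@@H](C)O[Si](c2ccccc2)(c2ccccc2)C(C)(C)C)[C@H](C(C)C)[C@H]2OC(C)(C)O[C@@H]12
F3 | step 7 | cis-fused 2-phenylthio ketone | O=C1[C@H]2C[C@@H](Sc3ccccc3)[C@H]([C@@H](C)O[Si](c3ccccc3)(c3ccccc3)C(C)(C)C)[C@H]2[C@H](C(C)C)[C@@H](OC3(C)C)[C@H]1O3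
F4 | step 7 | trans-fused 2-phenylthio ketone | O=C1[C@@H]2C[C@@H](Sc3ccccc3)[C@H]([C@@H](C)O[Si](c3ccccc3)(c3ccccc3)C(C)(C)C)[C@H]2[C@H](C(C)C)[C@@H](OC3(C)C)[C@H]1O3
F5 | step 7 | methylene sulfide | C=C1[C@@H]2C[C@@H](Sc3ccccc3)[C@H]([C@@H](C)O[Si](c3ccccc3)(c3ccccc3)C(C)(C)C)[C@H]2[C@H](C(C)C)[C@@H](OC3(C)C)[C@H]1O3
F6 | step 7 | α-chloro sulfide | C=C1[C@@H]2CC(Cl)(Sc3ccccc3)[C@H]([C@@H](C)O[Si](c3ccccc3)(c3ccccc3)C(C)(C)C)[C@H]2[C@H](C(C)C)[C@@H](OC3(C)C)[C@H]1O3
F7 | step 4 | α-acetyl lactone | C=C[C@]12OC(=O)[C@H](C(C)=O)[C@H]1[C@H](C(C)C)[C@H]3OC(C)(C)O[C@@H]23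
F8 | step 12 | C5 monoester | C=C1[C@@H]2CC(=O)[C@H]([C@@H](C)O[Si](c3ccccc3)(c3ccccc3)C(C)(C)C)[C@H]2[C@H](C(C)C)[C@@H](O)[C@H]1OC(=O)[C@@H](C)CC
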